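## Structural features

The target is a C24 acid, numbered from the carboxyl carbon C1, in which a 1,2-dioxane (ring B: the O–O unit and C3–C6) is bonded through C6–C7 to a 2,5-disubstituted tetrahydrofuran (ring A: C7–C10 and one oxygen). C3 carries the CH2CO2H arm, and C10 carries an unbranched C11–C24 chain with a conjugated (17Z,19E)-diene and a terminal C23=C24 alkene. The four stereocentres (3R,6R,7S,10R) form two 1,4-related pairs across the rings (C3/C6, trans in ring B; C7/C10, trans in ring A) and one contiguous pair at the ring junction (C6/C7, erythro). The fragile elements are the O–O bond, the Z,E-diene and the terminal alkene. The O–O bond is sensitive to phosphines, hydrides, hydrogenation and low-valent metals, and also to base, because C3 is β to the carboxyl carbon and the peroxide can leave by retro-Michael cleavage. The real difficulty is the ordering: the peroxide must arrive late, with defined configuration at the hindered C6 next to the ring A oxygen, after the diene is in place and with no reduction afterwards. The key step uses the fact that the ring A oxygen is bonded to both C7 and C10 and that C10 also bears the C11 methylene. O7 can therefore be an allyl ether oxygen, C10 a carbenoid carbon and the allyl group the source of C11–C13, so that ring A, the C10–C11 bond and the C10 configuration all derive from C7; the price is a C9 carbonyl that the target lacks.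

## Logic of the disconnections

35 ⇒ 34. The C1 acid is released last from its methyl ester (C1–OMe bond). A free carboxylate would switch off the C2=C3 acceptor needed for ring B and interfere with every basic step before it. The skeleton is unchanged, but the order of events becomes free. The forward hydrolysis must be cold and short so that the β-peroxy ester does not open by retro-Michael cleavage.

34 ⇒ 33 ⇒ 31 + 32. Ring B is opened at both C–O bonds: O–C3 as a conjugate addition of the C6 peroxide oxygen to the C2=C3 enoate of 33, and O–C6 as a substitution of the C6 sulfonate of 31 by 32. Both oxygens of the O–O unit then come from 32 in one late operation, and C3 becomes a trigonal carbon. Ring B and two stereocentres reduce to one carbinol centre of configuration 6S, opposite to the target, which is what chelation control delivers from the chiral pool. The forward step needs substitution with inversion at a secondary carbon next to ring A to outrun elimination, and the closure to favour the 3,6-trans ring.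

31 ⇒ 30 ⇒ 29. The sulfonate is traced to the alcohol 30 and this to its 4-methoxybenzyl ether 29 (O6–S and O6–benzyl bonds). The ether is the group that made chelation possible earlier and it can be removed oxidatively without hydrogenation. The forward debenzylation must spare the diene.

29 ⇒ 28 + 27, 28 ⇒ 26 ⇒ 25. The C2=C3 bond is cut; 27 supplies C1 and C2, and the C3 aldehyde 28 comes from the silyl-protected primary alcohol of 25. This removes the acceptor, which would not survive the ylide chemistry used before it. The olefination must be E-selective and is run without isolating 28.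

25 ⇒ 21 + 24, 24 ⇒ 22 + 23. The C17=C18 bond is cut to a non-stabilised C17 ylide and the enal 24, and the C19=C20 bond of 24 to 22 and 23. The whole unsaturated terminus becomes a seven-carbon aldehyde made in one step, and the ring A fragment keeps only a saturated chain. The forward Wittig reaction must be Z-selective at C17=C18 and must not isomerise C19=C20.

21 ⇒ 20 ⇒ 19 ⇒ 17 + 18. The C17–P bond is cut to the bromide 20, and the C12–C13 bond is cut as an alkene (19) that would arise by cross-metathesis of the allyl group of 17 with 18. The partner 18 brings C13–C17 with the leaving group already in place, so no alcohol has to be adjusted. Metathesis and hydrogenation must leave a benzylic ether and a primary bromide intact.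

17 ⇒ 16 ⇒ 15. A carbonyl is added retrosynthetically at C9 and masked as the sulfonyl hydrazone 16. The ketone is what makes C10 a carbenoid carbon in the preceding step. The forward deoxygenation must not epimerise C10 nor eliminate the ring oxygen β to C9.

15 ⇒ 14. The O–C10 and C10–C11 bonds are cut together. Ring A opens to an acyclic diazoketone whose only stereocentres are C6 and C7, and C11–C13 become an O-allyl group. One ring, two skeletal bonds and the C10 stereocentre are removed in one step. The carbenoid must select O7 over O6 and over C–H bonds, and the rearrangement must be 2,5-trans selective. The descriptors of 14 (4S,5S) and 15 (2R,5S,1′S) were checked against the target: they correspond to 6S,7S,10R, so only C6 has to be inverted later and no structure needed correction. In 17 and 19 the C10 descriptor reads S because the unsaturated side chain outranks C9; the geometry is unchanged. The protecting-group pattern of 14 is kept. The 4-methoxybenzyl ether is needed for chelation and is removable oxidatively. The tert-butyldiphenylsilyl ether survives acid, hydroxide and borane.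

14 ⇒ 13 ⇒ 11 + 12, 11 ⇒ 10. The C9–C10 bond is cut; C10 comes from 12 and the acyl group from the acid 11 through the mixed anhydride 13. The diazoketone becomes an ordinary β-alkoxy ester. A mild acyl activation is needed that does not eliminate the β-allyloxy group; 12 is a commercial solution and replaces free diazomethane.

10 ⇒ 8 + 9. The O7–allyl bond is cut (the oxygen-bound allyl carbon is the future C13). This leaves a simple aldol product. The etherification must be non-basic, because the alkoxide of a β-hydroxy ester undergoes retro-aldol cleavage and elimination; the acid-activated donor 9 is therefore used instead of a Williamson alkylation.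

8 ⇒ 6 + 7. The C7–C8 bond is cut as an acetate aldol. C7 is set from C6, and the fragment reduces to a five-carbon α-alkoxy aldehyde. A chelating Lewis acid and a chelating (benzylic) ether on O6 are required so that the threo isomer forms.

6 ⇒ 5 ⇒ 4 ⇒ 3 ⇒ 2 ⇒ 1. The aldehyde is traced through the alcohol 5, the arylidene acetal 4 and 3, and the triol 2 to the chiral-pool lactone 1, whose stereocentre becomes C6. One acetal differentiates the three hydroxyls and then delivers the benzylic ether to O6 by reductive opening. That opening must be regioselective.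

## Other disconnections considered

Alternative 1: The cut is made at C4–C5 and C8–C9, on both sides of the C6/C7 diol.
- **Forward step.** (2S,3S)-1,2:3,4-Diepoxybutane A1 would be opened at both CH2 termini by two equivalents of allylmagnesium bromide A2 with catalytic CuI A3 (monovalent copper). This would give (5S,6S)-deca-1,9-diene-5,6-diol A4, the C2–C11 segment.
- **In favour.** C6 and C7 would come straight from the chiral pool in the same threo (6S,7S) relationship as in 8, with no diastereoselective step. Here the alternative is better than the chosen plan, which depends on a chelate. One step would give ten carbons with an alkene at each end: C2=C3 is one cross-metathesis from the Michael acceptor, and C10=C11 is where ring A would close.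
- **Against.** A4 is C2-symmetric, so ring A must be closed from O7 onto C10=C11 while the identical O6/C3=C2 half stays open. This means stopping a statistical reaction at the mono stage. C10 would be set in that etherification with selectivity that depends on the method. C11 would then be a functionalised carbon next to ring A, from which C12–C24 must be attached by an sp3–sp3 coupling. A1 is a volatile bifunctional alkylating agent.
- **Comparison.** On structure the two plans are equal after ring A, since both need the same C6 inversion with 32 and the same ring B closure. On mechanism the epoxide opening is more robust than a carbenoid reaction. On step count the alternative is likely the shorter, because no ketone has to be removed. The chosen plan is preferred because it sets C10 through an ordered rearrangement and leaves an allyl group that is extended by metathesis.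

Alternative 2: The O–C6 bond of ring B and the O–C10 bond of ring A are cut in one relay.
- **Forward step.** The hydroperoxy epoxy mesylate A5 (3R hydroperoxide, 6S,7S trans-epoxide, 10S mesylate) would be treated with one equivalent of Cs2CO3 A6. The peroxide anion would open the epoxide at C6 (6-exo, inversion), and the C7 alkoxide set free would displace the C10 mesylate (5-exo, inversion), giving the bicyclic bis-silyl ether A7.
- **In favour.** Both rings and the junction would form in one step from an acyclic chain. Every stereocentre would be fixed by a reagent-controlled step and relayed stereospecifically. C3 in particular would be defined before cyclisation, which is better than the chosen plan, where C3 rests on substrate control in a Michael addition. An epoxide is also a better electrophile for a peroxide than the hindered sulfonate 31, again a point for the alternative.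
- **Against.** A5 must carry a free, configurationally defined secondary hydroperoxide next to an epoxide and a mesylate, and making that hydroperoxide needs the same kind of peroxide substitution as step 21. Three stereo-elements need three separate asymmetric steps. After the relay the O–O bond is present while C1 is still an alcohol and the diene is still missing, so an oxidation and a phosphorus ylide olefination would have to be run on a peroxide.
- **Comparison.** The alternative is better in ring-forming economy and in control of C3. It is worse in the order of events, because the chosen plan finishes the diene before any peroxide exists. Overall length should be similar.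

Alternative 3: The O–C7 bond of ring A is cut and the C6 oxygen is added in the same step.
- **Forward step.** Methyl (2E,6E,10R,17Z,19E)-10-hydroxytetracosa-2,6,17,19,23-pentaenoate A8 would be treated with Re2O7 A9 (heptavalent rhenium) buffered by 2,6-dimethylpyridine A10. The perrhenate ester of the C10 hydroxyl would add two oxygens syn across the (E)-C6=C7 alkene. This closes ring A trans and leaves a threo 6S hydroxyl in A11, which is the same compound as 30.
- **In favour.** The whole carbon chain, diene and enoate included, would be assembled before any ring. C7 and C6 would both derive from the single centre C10. The route would arrive at 30 without a ketone to remove, without an O6 protecting group and without an aldol. In step economy this alternative is clearly the better.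
- **Against.** The oxidant must choose C6=C7 over four other alkenes. Hydroxyl direction helps, but a strongly Lewis-acidic high-valent oxo-metal reagent is a risk for the Z,E-diene (isomerisation, ionisation). C10 needs its own asymmetric step, and the skipped polyene with an (E)-C6=C7 bond must be built linearly.
- **Comparison.** On structure the plans are equal from 30 onward. On mechanism both relay chirality across ring A, from C10 to C7 there and from C7 to C10 here. The chosen plan does this without an external oxidant and before the diene exists. It is longer but should be safer for the sensitive chain.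

Key step: step 10

Assumption: 7, 9, 12, 18, 22, 23, 27 and 32 are taken as purchasable; 7 is the silyl ketene acetal of methyl acetate.
Abbreviations in names: PMB = 4-methoxybenzyl; TBDPS = tert-butyldiphenylsilyl.

## Route

Step 1
Reactants: 1 (5S)-5-(hydroxymethyl)oxolan-2-one
Product: 2 (2S)-pentane-1,2,5-triol
Conditions: LiBH4, THF, 0 °C to rt; MeOH quench
Reagents that add atoms: none
Why: Hydride reduction of a γ-lactone opens it to the 1,4-diol; the stereocentre (the future C6) is not involved and stays S.

Step 2
Reactants: 2 (2S)-pentane-1,2,5-triol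
Product: 3 3-[(4S)-2-(4-methoxyphenyl)-1,3-dioxolan-4-yl]propan-1-ol (both acetal epimers)
Conditions: 4-MeOC6H4CH(OMe)2, PPTS (cat.), DMF, 40 °C, reduced pressure
Reagents that add atoms: 4-methoxybenzaldehyde dimethyl acetal, COc1ccc(cc1)C(OC)OC
Why: Acid-catalysed transacetalisation under thermodynamic control; only the 1,2-diol can form a five-membered arylidene acetal, so the C6 and C7 oxygens are tied up and the C3 hydroxyl stays free.

Step 3
Reactants: 3 3-[(4S)-2-(4-methoxyphenyl)-1,3-dioxolan-4-yl]propan-1-ol
Product: 4 tert-butyl{3-[(4S)-2-(4-methoxyphenyl)-1,3-dioxolan-4-yl]propoxy}diphenylsilane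
Conditions: t-BuPh2SiCl, imidazole, CH2Cl2, 0 °C to rt
Reagents that add atoms: tert-butyl(chloro)diphenylsilane, CC(C)(C)[Si](Cl)(c1ccccc1)c1ccccc1
Why: Silylation of the remaining primary alcohol; this silyl ether tolerates the triflic acid of step 7, the hydroxide of step 8 and the borane of step 12.

Step 4
Reactants: 4 tert-butyl{3-[(4S)-2-(4-methoxyphenyl)-1,3-dioxolan-4-yl]propoxy}diphenylsilane
Product: 5 (2S)-2-(PMB-oxy)-5-(TBDPS-oxy)pentan-1-ol
Conditions: i-Bu2AlH (3 equiv), CH2Cl2, −78 to 0 °C; aq. KNaC4H4O6 (potassium sodium tartrate)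
Reagents that add atoms: none
Why: Regioselective reductive opening of a 4-methoxybenzylidene acetal; aluminium coordinates the less hindered primary oxygen, that C–O bond breaks and hydride adds to the oxocarbenium ion, which should leave the benzylic ether on the secondary oxygen.

Step 5
Reactants: 5 (2S)-2-(PMB-oxy)-5-(TBDPS-oxy)pentan-1-ol
Product: 6 (2S)-2-(PMB-oxy)-5-(TBDPS-oxy)pentanal
Conditions: Dess–Martin periodinane, NaHCO3, CH2Cl2, 0 °C to rt; used crude
Reagents that add atoms: none
Why: Dess–Martin oxidation under buffered, non-basic conditions, so the α-alkoxy aldehyde should not epimerise.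

Step 6
Reactants: 6 (2S)-2-(PMB-oxy)-5-(TBDPS-oxy)pentanal; 7 tert-butyl[(1-methoxyethenyl)oxy]dimethylsilane
Product: 8 methyl (3S,4S)-3-hydroxy-4-(PMB-oxy)-7-(TBDPS-oxy)heptanoate
Conditions: MgBr2·OEt2 (3 equiv), CH2Cl2, −78 to −20 °C; aq. NH4Cl
Reagents that add atoms: 7 tert-butyl[(1-methoxyethenyl)oxy]dimethylsilane, C=C(OC)O[Si](C)(C)C(C)(C)C
Why: Mukaiyama aldol addition under Cram chelate control; magnesium bridges the aldehyde oxygen and the PMB ether oxygen and the ketene acetal attacks the face anti to the C5 chain, which should give the threo (6S,7S) product and so sets C7.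

Step 7
Reactants: 8 methyl (3S,4S)-3-hydroxy-4-(PMB-oxy)-7-(TBDPS-oxy)heptanoate; 9 allyl 2,2,2-trichloroacetimidate
Product: 10 methyl (3S,4S)-3-(allyloxy)-4-(PMB-oxy)-7-(TBDPS-oxy)heptanoate
Conditions: CF3SO3H (5–10 mol%), cyclohexane–CH2Cl2 (2:1), 0 °C to rt
Reagents that add atoms: 9 allyl 2,2,2-trichloroacetimidate, C=CCOC(=N)C(Cl)(Cl)Cl
Why: Acid-catalysed O-alkylation by an allyl trichloroacetimidate (protonated imidate as allyl donor, trichloroacetamide as leaving group); without base the β-hydroxy ester cannot undergo retro-aldol cleavage or β-elimination.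

Step 8
Reactants: 10 methyl (3S,4S)-3-(allyloxy)-4-(PMB-oxy)-7-(TBDPS-oxy)heptanoate
Product: 11 (3S,4S)-3-(allyloxy)-4-(PMB-oxy)-7-(TBDPS-oxy)heptanoic acid
Conditions: LiOH·H2O, THF–MeOH–H2O, 0 °C to rt; 1 M HCl to pH 3
Reagents that add atoms: lithium hydroxide, [Li+].[OH-]
Why: Saponification of the methyl ester; the silyl ether, the two ethers and both stereocentres are stable to cold aqueous LiOH.

Step 9
Reactants: 11 (3S,4S)-3-(allyloxy)-4-(PMB-oxy)-7-(TBDPS-oxy)heptanoic acid; 12 (trimethylsilyl)diazomethane
Product: 14 (4S,5S)-4-(allyloxy)-1-diazo-5-(PMB-oxy)-8-(TBDPS-oxy)octan-2-one, via mixed isobutyl carbonic anhydride 13 (not isolated)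
Conditions: i-BuOCOCl, Et3N, THF, −20 °C; then Me3SiCHN2 (2 equiv), MeCN, 0 °C to rt; aq. NaHCO3
Reagents that add atoms: 12 (trimethylsilyl)diazomethane, C[Si](C)(C)C=[N+]=[N-]; isobutyl chloroformate, CC(C)COC(Cl)=O (its atoms remain only in 13)
Why: Acylation of a diazoalkane by a mixed carbonic anhydride (Arndt–Eistert-type diazoketone synthesis); the diazo carbon attacks the activated acyl group and the silyl group is lost to the carbonate leaving group or on work-up.

Step 10
Reactants: 14 (4S,5S)-4-(allyloxy)-1-diazo-5-(PMB-oxy)-8-(TBDPS-oxy)octan-2-one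
Product: 15 (2R,5S)-2-allyl-5-[(1S)-1-(PMB-oxy)-4-(TBDPS-oxy)butyl]oxolan-3-one
Conditions: Cu(acac)2 (10 mol%), CH2Cl2, reflux, slow addition of 14 at high dilution
Reagents that add atoms: none
Why: Cu(acac)2 (a divalent copper precatalyst) decomposes 14 with loss of N2 to an electrophilic copper carbenoid at C10. A lone pair of the allyl ether oxygen on C7 adds to this carbon and closes ring A as a five-membered cyclic oxonium ylide (O–C10 bond; closure exo with respect to the Cu=C10 bond through the C7–C8–C9–C10 tether). The allyl group then moves from oxygen to C10 by a suprafacial [2,3]-sigmatropic shift with allylic transposition, which forms the C10–C11 bond and leaves the C9 ketone. The closest known reaction type is the copper-catalysed tandem oxonium ylide formation and [2,3] rearrangement of β-allyloxy α-diazoketones to 2,5-dialkyl tetrahydrofuran-3-ones. The new stereocentre C10 is controlled by C7: in the envelope transition state the C7 side chain lies pseudo-equatorial and the allyl group is delivered to the opposite face of the ylide carbon, which should give the 2,5-trans ketone (2R,5S). The step needs chemoselectivity for O7 over the benzylic ether oxygen on C6, over C–H insertion at C6 and over cyclopropanation of the allyl alkene; the five-membered size of the O7 ylide, the preference of copper acetylacetonate carbenoids for ylide formation and slow addition should secure it. It also needs the [2,3] shift to outrun the [1,2] shift, which the allyl group ensures.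

Step 11
Reactants: 15 (2R,5S)-2-allyl-5-[(1S)-1-(PMB-oxy)-4-(TBDPS-oxy)butyl]oxolan-3-one
Product: 16 N′-{(2R,5S)-2-allyl-5-[(1S)-1-(PMB-oxy)-4-(TBDPS-oxy)butyl]oxolan-3-ylidene}-4-methylbenzenesulfonohydrazide (E/Z mixture)
Conditions: TsNHNH2, MgSO4, THF, rt
Reagents that add atoms: 4-methylbenzenesulfonohydrazide, Cc1ccc(cc1)S(=O)(=O)NN
Why: Condensation of the ketone with the sulfonyl hydrazide; neutral conditions at room temperature are chosen to limit enolisation (ene-hydrazine formation) towards C10.

Step 12
Reactants: 16 N′-{(2R,5S)-2-allyl-5-[(1S)-1-(PMB-oxy)-4-(TBDPS-oxy)butyl]oxolan-3-ylidene}-4-methylbenzenesulfonohydrazide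
Product: 17 (2S,5S)-2-allyl-5-[(1S)-1-(PMB-oxy)-4-(TBDPS-oxy)butyl]oxolane
Conditions: catecholborane, CHCl3, 0 °C to rt; then NaOAc·3H2O, reflux
Reagents that add atoms: none
Why: Reductive deoxygenation of a tosylhydrazone with catecholborane; hydride adds to C=N, acetate induces loss of sulfinate to an alkyl diazene, and this extrudes N2 to leave CH2 at C9. No stereocentre is touched; the C10 descriptor changes from R to S only because the allyl branch now outranks C9.

Step 13
Reactants: 17 (2S,5S)-2-allyl-5-[(1S)-1-(PMB-oxy)-4-(TBDPS-oxy)butyl]oxolane; 18 6-bromohex-1-ene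
Product: 20 (2R,5S)-2-(7-bromoheptyl)-5-[(1S)-1-(PMB-oxy)-4-(TBDPS-oxy)butyl]oxolane, via bromoheptenyl oxolane 19 (not isolated)
Conditions: second-generation Grubbs catalyst (H2IMes)(PCy3)Cl2Ru=CHPh (5 mol%), 18 (4 equiv), CH2Cl2, 40 °C; then EtOAc, PtO2, H2 (1 atm), rt
Reagents that add atoms: 18 6-bromohex-1-ene, C=CCCCCBr
Why: Olefin cross-metathesis of two unhindered terminal alkenes, driven by loss of ethene and excess 18, then hydrogenation of the new C12=C13 alkene in the same flask (its E/Z ratio is irrelevant). PtO2 in neutral EtOAc should leave the benzylic ether, the silyl ether and the primary C–Br bond intact.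

Step 14
Reactants: 20 (2R,5S)-2-(7-bromoheptyl)-5-[(1S)-1-(PMB-oxy)-4-(TBDPS-oxy)butyl]oxolane
Product: 21 (7-{(2R,5S)-5-[(1S)-1-(PMB-oxy)-4-(TBDPS-oxy)butyl]oxolan-2-yl}heptyl)triphenylphosphonium bromide
Conditions: PPh3, MeCN, reflux
Reagents that add atoms: triphenylphosphine, c1ccc(cc1)P(c1ccccc1)c1ccccc1
Why: SN2 quaternisation of triphenylphosphine by the primary bromide; the ethers are inert.

Step 15
Reactants: 22 pent-4-enal; 23 (triphenyl-λ5-phosphanylidene)acetaldehyde
Product: 24 (2E)-hepta-2,6-dienal
Conditions: toluene, 80 °C (22 in slight excess)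
Reagents that add atoms: 23 (triphenyl-λ5-phosphanylidene)acetaldehyde, O=CC=P(c1ccccc1)(c1ccccc1)c1ccccc1
Why: Wittig reaction of a stabilised formyl ylide, which is E-selective and adds C18 and C19; a slight excess of 22 limits a second homologation.

Step 16
Reactants: 21 (7-{(2R,5S)-5-[(1S)-1-(PMB-oxy)-4-(TBDPS-oxy)butyl]oxolan-2-yl}heptyl)triphenylphosphonium bromide; 24 (2E)-hepta-2,6-dienal
Product: 25 (2R,5S)-2-[(7Z,9E)-tetradeca-7,9,13-trien-1-yl]-5-[(1S)-1-(PMB-oxy)-4-(TBDPS-oxy)butyl]oxolane
Conditions: NaN(SiMe3)2, THF, −78 to 0 °C; then 24, −78 to 0 °C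
Reagents that add atoms: 24 (2E)-hepta-2,6-dienal, C=CCC/C=C/C=O
Why: Wittig reaction of a non-stabilised ylide under lithium-free conditions; the kinetically formed cis-oxaphosphetane collapses to the Z alkene at C17=C18, and the E geometry of C19=C20 is carried in unchanged with 24.

Step 17
Reactants: 25 (2R,5S)-2-[(7Z,9E)-tetradeca-7,9,13-trien-1-yl]-5-[(1S)-1-(PMB-oxy)-4-(TBDPS-oxy)butyl]oxolane
Product: 26 (4S)-4-(PMB-oxy)-4-{(2S,5R)-5-[(7Z,9E)-tetradeca-7,9,13-trien-1-yl]oxolan-2-yl}butan-1-ol
Conditions: Bu4NF, THF, 0 °C to rt; aq. NH4Cl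
Reagents that add atoms: none
Why: Fluoride-induced cleavage of the silyl ether, driven by the strong Si–F bond; nothing else in 25 reacts with fluoride.

Step 18
Reactants: 26 (4S)-4-(PMB-oxy)-4-{(2S,5R)-5-[(7Z,9E)-tetradeca-7,9,13-trien-1-yl]oxolan-2-yl}butan-1-ol; 27 methyl (triphenyl-λ5-phosphanylidene)acetate
Product: 29 methyl (2E,6S)-6-(PMB-oxy)-6-{(2S,5R)-5-[(7Z,9E)-tetradeca-7,9,13-trien-1-yl]oxolan-2-yl}hex-2-enoate, via butanal 28 (not isolated)
Conditions: Dess–Martin periodinane, NaHCO3, CH2Cl2, 0 °C to rt; then 27, rt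
Reagents that add atoms: 27 methyl (triphenyl-λ5-phosphanylidene)acetate, COC(=O)C=P(c1ccccc1)(c1ccccc1)c1ccccc1
Why: Dess–Martin oxidation to the aldehyde, then a Wittig reaction with a stabilised ylide in the same flask, which should give the (E)-enoate and adds C1 and C2.

Step 19
Reactants: 29 methyl (2E,6S)-6-(PMB-oxy)-6-{(2S,5R)-5-[(7Z,9E)-tetradeca-7,9,13-trien-1-yl]oxolan-2-yl}hex-2-enoate
Product: 30 methyl (2E,6S)-6-hydroxy-6-{(2S,5R)-5-[(7Z,9E)-tetradeca-7,9,13-trien-1-yl]oxolan-2-yl}hex-2-enoate
Conditions: DDQ, CH2Cl2–pH 7 buffer, 0 °C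
Reagents that add atoms: none
Why: Oxidative cleavage of the 4-methoxybenzyl ether by DDQ (hydride abstraction at the electron-rich benzylic position, then hydrolysis of the oxocarbenium ion); buffered, cold conditions are chosen to spare the diene.

Step 20
Reactants: 30 methyl (2E,6S)-6-hydroxy-6-{(2S,5R)-5-[(7Z,9E)-tetradeca-7,9,13-trien-1-yl]oxolan-2-yl}hex-2-enoate
Product: 31 methyl (2E,6S)-6-(methanesulfonyloxy)-6-{(2S,5R)-5-[(7Z,9E)-tetradeca-7,9,13-trien-1-yl]oxolan-2-yl}hex-2-enoate
Conditions: MeSO2Cl, Et3N, CH2Cl2, −20 to 0 °C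
Reagents that add atoms: methanesulfonyl chloride, CS(Cl)(=O)=O
Why: Sulfonylation of the secondary alcohol with retention at C6 (the C–O bond is not broken); low temperature suppresses base-induced oxa-Michael closure onto the enoate.

Step 21
Reactants: 31 methyl (2E,6S)-6-(methanesulfonyloxy)-6-{(2S,5R)-5-[(7Z,9E)-tetradeca-7,9,13-trien-1-yl]oxolan-2-yl}hex-2-enoate; 32 hydrogen peroxide
Product: 34 methyl 2-[(3R,6R)-6-{(2S,5R)-5-[(7Z,9E)-tetradeca-7,9,13-trien-1-yl]oxolan-2-yl}-1,2-dioxan-3-yl]acetate, via C6 hydroperoxide 33 (not isolated)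
Conditions: 50% aq. H2O2 (large excess), KOH, MeOH–THF, 0 °C to rt; crude 33, then Et2NH, CF3CH2OH, rt
Reagents that add atoms: 32 hydrogen peroxide, OO
Why: SN2 displacement of the secondary mesylate by hydroperoxide anion, a strong α-effect nucleophile, inverts C6 (6S to 6R); the peroxide anion then adds to C3 of the enoate in a 6-exo-trig peroxy-Michael closure. A chair transition state with both substituents equatorial, and reversibility of the addition under base, should favour the 3,6-trans (3R) ring B.

Step 22
Reactants: 34 methyl 2-[(3R,6R)-6-{(2S,5R)-5-[(7Z,9E)-tetradeca-7,9,13-trien-1-yl]oxolan-2-yl}-1,2-dioxan-3-yl]acetate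
Product: 35 2-[(3R,6R)-6-{(2S,5R)-5-[(7Z,9E)-tetradeca-7,9,13-trien-1-yl]oxolan-2-yl}-1,2-dioxan-3-yl]acetic acid
Conditions: LiOH, THF–H2O, 0 °C; 1 M HCl to pH 3
Reagents that add atoms: lithium hydroxide, [Li+].[OH-]
Why: Saponification of the methyl ester with LiOH at 0 °C, conditions under which dialkyl peroxides and the diene should survive; careful acidification releases 35.

## Compound list

1 | (5S)-5-(hydroxymethyl)oxolan-2-one | O=C1CC[C@@H](CO)O1 | starting material
2 | (2S)-pentane-1,2,5-triol | OCCC[C@@H](CO)O | intermediate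
3 | 3-[(4S)-2-(4-methoxyphenyl)-1,3-dioxolan-4-yl]propan-1-ol (both acetal epimers) | OCCC[C@H]1COC(c2ccc(OC)cc2)O1 | intermediate
4 | tert-butyl{3-[(4S)-2-(4-methoxyphenyl)-1,3-dioxolan-4-yl]propoxy}diphenylsilane | CC(C)(C)[Si](c1ccccc1)(c1ccccc1)OCCC[C@H]1COC(c2ccc(OC)cc2)O1 | intermediate
5 | (2S)-5-[(tert-butyldiphenylsilyl)oxy]-2-[(4-methoxybenzyl)oxy]pentan-1-ol | CC(C)(C)[Si](c1ccccc1)(c1ccccc1)OCCC[C@@H](CO)OCc1ccc(OC)cc1 | intermediate
6 | (2S)-5-[(tert-butyldiphenylsilyl)oxy]-2-[(4-methoxybenzyl)oxy]pentanal | CC(C)(C)[Si](c1ccccc1)(c1ccccc1)OCCC[C@@H](C=O)OCc1ccc(OC)cc1 | intermediate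
7 | tert-butyl[(1-methoxyethenyl)oxy]dimethylsilane | C=C(OC)O[Si](C)(C)C(C)(C)C | starting material
8 | methyl (3S,4S)-7-[(tert-butyldiphenylsilyl)oxy]-3-hydroxy-4-[(4-methoxybenzyl)oxy]heptanoate | COC(=O)C[C@H](O)[C@@H](OCc1ccc(OC)cc1)CCCO[Si](c1ccccc1)(c1ccccc1)C(C)(C)C | intermediate
9 | allyl 2,2,2-trichloroacetimidate | C=CCOC(=N)C(Cl)(Cl)Cl | starting material
10 | methyl (3S,4S)-3-(allyloxy)-7-[(tert-butyldiphenylsilyl)oxy]-4-[(4-methoxybenzyl)oxy]heptanoate | COC(=O)C[C@H](OCC=C)[C@@H](OCc1ccc(OC)cc1)CCCO[Si](c1ccccc1)(c1ccccc1)C(C)(C)C | intermediate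
11 | (3S,4S)-3-(allyloxy)-7-[(tert-butyldiphenylsilyl)oxy]-4-[(4-methoxybenzyl)oxy]heptanoic acid | OC(=O)C[C@H](OCC=C)[C@@H](OCc1ccc(OC)cc1)CCCO[Si](c1ccccc1)(c1ccccc1)C(C)(C)C | intermediate
12 | (trimethylsilyl)diazomethane | C[Si](C)(C)C=[N+]=[N-] | starting material
13 | mixed anhydride of 11 with isobutyl hydrogen carbonate | CC(C)COC(=O)OC(=O)C[C@H](OCC=C)[C@@H](OCc1ccc(OC)cc1)CCCO[Si](c1ccccc1)(c1ccccc1)C(C)(C)C | intermediate (not isolated)
14 | (4S,5S)-4-(allyloxy)-8-[(tert-butyldiphenylsilyl)oxy]-1-diazo-5-[(4-methoxybenzyl)oxy]octan-2-one | [N-]=[N+]=CC(=O)C[C@H](OCC=C)[C@@H](OCc1ccc(OC)cc1)CCCO[Si](c1ccccc1)(c1ccccc1)C(C)(C)C | intermediate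
15 | (2R,5S)-2-allyl-5-{(1S)-4-[(tert-butyldiphenylsilyl)oxy]-1-[(4-methoxybenzyl)oxy]butyl}oxolan-3-one | C=CC[C@@H]1C(=O)C[C@@H]([C@@H](OCc2ccc(OC)cc2)CCCO[Si](c2ccccc2)(c2ccccc2)C(C)(C)C)O1 | intermediate
16 | N′-[(2R,5S)-2-allyl-5-{(1S)-4-[(tert-butyldiphenylsilyl)oxy]-1-[(4-methoxybenzyl)oxy]butyl}oxolan-3-ylidene]-4-methylbenzenesulfonohydrazide (E/Z mixture) | C=CC[C@@H]1C(=NNS(=O)(=O)c2ccc(C)cc2)C[C@@H]([C@@H](OCc2ccc(OC)cc2)CCCO[Si](c2ccccc2)(c2ccccc2)C(C)(C)C)O1 | intermediate
17 | (2S,5S)-2-allyl-5-{(1S)-4-[(tert-butyldiphenylsilyl)oxy]-1-[(4-methoxybenzyl)oxy]butyl}oxolane | C=CC[C@@H]1CC[C@@H]([C@@H](OCc2ccc(OC)cc2)CCCO[Si](c2ccccc2)(c2ccccc2)C(C)(C)C)O1 | intermediate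
18 | 6-bromohex-1-ene | C=CCCCCBr | starting material
19 | (2S,5S)-2-(7-bromohept-2-en-1-yl)-5-{(1S)-4-[(tert-butyldiphenylsilyl)oxy]-1-[(4-methoxybenzyl)oxy]butyl}oxolane (E/Z mixture) | BrCCCCC=CC[C@@H]1CC[C@@H]([C@@H](OCc2ccc(OC)cc2)CCCO[Si](c2ccccc2)(c2ccccc2)C(C)(C)C)O1 | intermediate (not isolated)
20 | (2R,5S)-2-(7-bromoheptyl)-5-{(1S)-4-[(tert-butyldiphenylsilyl)oxy]-1-[(4-methoxybenzyl)oxy]butyl}oxolane | BrCCCCCCC[C@@H]1CC[C@@H]([C@@H](OCc2ccc(OC)cc2)CCCO[Si](c2ccccc2)(c2ccccc2)C(C)(C)C)O1 | intermediate
21 | {7-[(2R,5S)-5-{(1S)-4-[(tert-butyldiphenylsilyl)oxy]-1-[(4-methoxybenzyl)oxy]butyl}oxolan-2-yl]heptyl}triphenylphosphonium bromide | [Br-].c1ccc(cc1)[P+](c1ccccc1)(c1ccccc1)CCCCCCC[C@@H]1CC[C@@H]([C@@H](OCc2ccc(OC)cc2)CCCO[Si](c2ccccc2)(c2ccccc2)C(C)(C)C)O1 | intermediate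
22 | pent-4-enal | C=CCCC=O | starting material
23 | (triphenyl-λ5-phosphanylidene)acetaldehyde | O=CC=P(c1ccccc1)(c1ccccc1)c1ccccc1 | starting material
24 | (2E)-hepta-2,6-dienal | C=CCC/C=C/C=O | intermediate
25 | (2R,5S)-2-[(7Z,9E)-tetradeca-7,9,13-trien-1-yl]-5-{(1S)-4-[(tert-butyldiphenylsilyl)oxy]-1-[(4-methoxybenzyl)oxy]butyl}oxolane | C=CCC/C=C/C=C\CCCCCC[C@@H]1CC[C@@H]([C@@H](OCc2ccc(OC)cc2)CCCO[Si](c2ccccc2)(c2ccccc2)C(C)(C)C)O1 | intermediate
26 | (4S)-4-[(4-methoxybenzyl)oxy]-4-{(2S,5R)-5-[(7Z,9E)-tetradeca-7,9,13-trien-1-yl]oxolan-2-yl}butan-1-ol | C=CCC/C=C/C=C\CCCCCC[C@@H]1CC[C@@H]([C@@H](OCc2ccc(OC)cc2)CCCO)O1 | intermediate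
27 | methyl (triphenyl-λ5-phosphanylidene)acetate | COC(=O)C=P(c1ccccc1)(c1ccccc1)c1ccccc1 | starting material
28 | (4S)-4-[(4-methoxybenzyl)oxy]-4-{(2S,5R)-5-[(7Z,9E)-tetradeca-7,9,13-trien-1-yl]oxolan-2-yl}butanal | C=CCC/C=C/C=C\CCCCCC[C@@H]1CC[C@@H]([C@@H](OCc2ccc(OC)cc2)CCC=O)O1 | intermediate (not isolated)
29 | methyl (2E,6S)-6-[(4-methoxybenzyl)oxy]-6-{(2S,5R)-5-[(7Z,9E)-tetradeca-7,9,13-trien-1-yl]oxolan-2-yl}hex-2-enoate | C=CCC/C=C/C=C\CCCCCC[C@@H]1CC[C@@H]([C@@H](OCc2ccc(OC)cc2)CC/C=C/C(=O)OC)O1 | intermediate
30 | methyl (2E,6S)-6-hydroxy-6-{(2S,5R)-5-[(7Z,9E)-tetradeca-7,9,13-trien-1-yl]oxolan-2-yl}hex-2-enoate | C=CCC/C=C/C=C\CCCCCC[C@@H]1CC[C@@H]([C@@H](O)CC/C=C/C(=O)OC)O1 | intermediate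
31 | methyl (2E,6S)-6-[(methanesulfonyl)oxy]-6-{(2S,5R)-5-[(7Z,9E)-tetradeca-7,9,13-trien-1-yl]oxolan-2-yl}hex-2-enoate | C=CCC/C=C/C=C\CCCCCC[C@@H]1CC[C@@H]([C@@H](OS(C)(=O)=O)CC/C=C/C(=O)OC)O1 | intermediate
32 | hydrogen peroxide | OO | starting material
33 | methyl (2E,6R)-6-hydroperoxy-6-{(2S,5R)-5-[(7Z,9E)-tetradeca-7,9,13-trien-1-yl]oxolan-2-yl}hex-2-enoate | C=CCC/C=C/C=C\CCCCCC[C@@H]1CC[C@@H]([C@H](OO)CC/C=C/C(=O)OC)O1 | intermediate (not isolated)
34 | methyl 2-[(3R,6R)-6-{(2S,5R)-5-[(7Z,9E)-tetradeca-7,9,13-trien-1-yl]oxolan-2-yl}-1,2-dioxan-3-yl]acetate | C=CCC/C=C/C=C\CCCCCC[C@@H]1CC[C@@H]([C@H]2CC[C@H](CC(=O)OC)OO2)O1 | intermediate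
35 | 2-[(3R,6R)-6-{(2S,5R)-5-[(7Z,9E)-tetradeca-7,9,13-trien-1-yl]oxolan-2-yl}-1,2-dioxan-3-yl]acetic acid | C=CCC/C=C/C=C\CCCCCC[C@@H]1CC[C@@H]([C@H]2CC[C@H](CC(=O)O)OO2)O1 | target

## Step count and least certain steps

Total step count: 22. Longest linear sequence: 21 steps (steps 1 to 14 and 16 to 22, from 1 to 35); step 15 is a one-step side branch.

Step 10 (key step). The most likely failure is loss of chemoselectivity at the carbenoid: capture by the benzylic ether oxygen on C6 through a six-membered ylide followed by a benzyl shift, or insertion into the activated C6–H bond. Both sites are five or six atoms from C10, as O7 is. Carbene dimerisation is a further risk if the addition is not slow.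

The fallback sets out from 6 and comes back at 17. Aldehyde 6 would be treated with [2-(1,3-dioxolan-2-yl)ethyl]magnesium bromide (MgBr2·OEt2, CH2Cl2–THF, −78 °C). The same chelate as in step 6 should give (3S,4S)-7-[(tert-butyldiphenylsilyl)oxy]-1-(1,3-dioxolan-2-yl)-4-[(4-methoxybenzyl)oxy]heptan-3-ol F1. PPTS in methanol would exchange the dioxolane and close the C7 hydroxyl onto C10 to give the lactol ether (5S)-2-methoxy-5-{(1S)-4-[(tert-butyldiphenylsilyl)oxy]-1-[(4-methoxybenzyl)oxy]butyl}oxolane F2 as both anomers. Allyltrimethylsilane and BF3·OEt2 (CH2Cl2, −78 °C) would then add to the ring oxocarbenium ion (Hosomi–Sakurai type) to give 17 together with its C10 epimer, to be separated. This path needs no C9 ketone and is shorter, but the C10 configuration would rest on a modest facial bias of the oxocarbenium ion, so it is held in reserve.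

Step 21. The most likely failure is slow bimolecular displacement at C6, a secondary carbon flanked by the oxygen-bearing C7. Elimination towards C5, participation of the ring A oxygen (retention or ring expansion) and hydrolysis of the ester by the basic peroxide medium would then compete. Incomplete stereocontrol at C3 in the closure is the second concern.

The fallback sets out from 30 and comes back at 33. Alcohol 30 would be converted (Tf2O, 2,6-lutidine, CH2Cl2, −78 °C) into methyl (2E,6S)-6-{(2S,5R)-5-[(7Z,9E)-tetradeca-7,9,13-trien-1-yl]oxolan-2-yl}-6-[(trifluoromethanesulfonyl)oxy]hex-2-enoate F3. This much better electrophile would alkylate the potassium salt (KOt-Bu, THF, 0 °C) of 2-methoxypropan-2-yl hydroperoxide F4, a monoprotected peroxide made in one step by ozonolysis of 2,3-dimethylbut-2-ene in methanol. The substitution should proceed with inversion to give the peroxyketal methyl (2E,6R)-6-[(2-methoxypropan-2-yl)peroxy]-6-{(2S,5R)-5-[(7Z,9E)-tetradeca-7,9,13-trien-1-yl]oxolan-2-yl}hex-2-enoate F5. Aqueous acetic acid in THF would release 33, which is closed to 34 with Et2NH in CF3CH2OH as in step 21. Displacement and ring closure are thereby separated, and no hydroxide touches the ester.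

Step 12 (with step 11). The most likely failures are epimerisation at C10 through the ene-hydrazine tautomer of 16, and β-elimination of the ring oxygen from C10 (ring opening) when the diazene collapses with carbanion character at C9.

The fallback sets out from 15 and comes back at 17. Ketone 15 would be reduced (NaBH4, MeOH, −20 °C) to (2R,5S)-2-allyl-5-{(1S)-4-[(tert-butyldiphenylsilyl)oxy]-1-[(4-methoxybenzyl)oxy]butyl}oxolan-3-ol F6; either C9 epimer serves. This would be converted with 1,1′-thiocarbonyldiimidazole (toluene, 60 °C) into O-[(2R,5S)-2-allyl-5-{(1S)-4-[(tert-butyldiphenylsilyl)oxy]-1-[(4-methoxybenzyl)oxy]butyl}oxolan-3-yl] 1H-imidazole-1-carbothioate F7. Reduction with Bu3SnH and AIBN (toluene, 90 °C; Barton–McCombie deoxygenation) would give 17. A C9 radical does not expel a β-oxygen, and C10 is never enolisable.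

Step 7. The most likely failure is loss or transfer of the acid-labile 4-methoxybenzyl group under the Brønsted acid before the hindered C7 hydroxyl is allylated.

The fallback sets out from 8 and comes back at 10, and makes no new compound. Alcohol 8 would be allylated under neutral conditions by palladium-catalysed decarboxylative etherification with allyl tert-butyl carbonate (Pd(PPh3)4, zerovalent palladium, THF, 60 °C; Tsuji–Trost type). A π-allylpalladium cation is trapped by the alcohol, and only a transient trace of alkoxide is present.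

## Further compounds

F1 | step 10 | (3S,4S)-7-[(tert-butyldiphenylsilyl)oxy]-1-(1,3-dioxolan-2-yl)-4-[(4-methoxybenzyl)oxy]heptan-3-ol | O1CCOC1CC[C@H](O)[C@@H](OCc1ccc(OC)cc1)CCCO[Si](c1ccccc1)(c1ccccc1)C(C)(C)C
F2 | step 10 | (5S)-2-methoxy-5-{(1S)-4-[(tert-butyldiphenylsilyl)oxy]-1-[(4-methoxybenzyl)oxy]butyl}oxolane (both anomers) | COC1CC[C@@H]([C@@H](OCc2ccc(OC)cc2)CCCO[Si](c2ccccc2)(c2ccccc2)C(C)(C)C)O1
F3 | step 21 | methyl (2E,6S)-6-{(2S,5R)-5-[(7Z,9E)-tetradeca-7,9,13-trien-1-yl]oxolan-2-yl}-6-[(trifluoromethanesulfonyl)oxy]hex-2-enoate | C=CCC/C=C/C=C\CCCCCC[C@@H]1CC[C@@H]([C@@H](OS(=O)(=O)C(F)(F)F)CC/C=C/C(=O)OC)O1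
F4 | step 21 | 2-methoxypropan-2-yl hydroperoxide | COC(C)(C)OO
F5 | step 21 | methyl (2E,6R)-6-[(2-methoxypropan-2-yl)peroxy]-6-{(2S,5R)-5-[(7Z,9E)-tetradeca-7,9,13-trien-1-yl]oxolan-2-yl}hex-2-enoate | C=CCC/C=C/C=C\CCCCCC[C@@H]1CC[C@@H]([C@H](OOC(C)(C)OC)CC/C=C/C(=O)OC)O1
F6 | step 12 | (2R,5S)-2-allyl-5-{(1S)-4-[(tert-butyldiphenylsilyl)oxy]-1-[(4-methoxybenzyl)oxy]butyl}oxolan-3-ol (C3 epimers) | C=CC[C@@H]1C(O)C[C@@H]([C@@H](OCc2ccc(OC)cc2)CCCO[Si](c2ccccc2)(c2ccccc2)C(C)(C)C)O1
F7 | step 12 | O-[(2R,5S)-2-allyl-5-{(1S)-4-[(tert-butyldiphenylsilyl)oxy]-1-[(4-methoxybenzyl)oxy]butyl}oxolan-3-yl] 1H-imidazole-1-carbothioate | C=CC[C@@H]1C(OC(=S)n2ccnc2)C[C@@H]([C@@H](OCc2ccc(OC)cc2)CCCO[Si](c2ccccc2)(c2ccccc2)C(C)(C)C)O1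
F0 | step 7 | none | none
A1 | alternative 1 | (2S,3S)-1,2:3,4-diepoxybutane | C1O[C@@H]1[C@@H]1CO1
A2 | alternative 1 | allylmagnesium bromide | C=CC[Mg]Br
A3 | alternative 1 | copper iodide, CuI | [Cu]I
A4 | alternative 1 | (5S,6S)-deca-1,9-diene-5,6-diol | C=CCC[C@H](O)[C@@H](O)CCC=C
A5 | alternative 2 | (3R,6S,7S,10S)-17-[(tert-butyldimethylsilyl)oxy]-1-[(tert-butyldiphenylsilyl)oxy]-6,7-epoxy-3-hydroperoxyheptadecan-10-yl methanesulfonate (target numbering) | CC(C)(C)[Si](C)(C)OCCCCCCC[C@H](OS(C)(=O)=O)CC[C@@H]1O[C@H]1CC[C@@H](OO)CCO[Si](c1ccccc1)(c1ccccc1)C(C)(C)C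
A6 | alternative 2 | caesium carbonate, Cs2CO3 | [Cs+].[Cs+].[O-]C([O-])=O
A7 | alternative 2 | (3R,6R)-3-{2-[(tert-butyldiphenylsilyl)oxy]ethyl}-6-[(2S,5R)-5-{7-[(tert-butyldimethylsilyl)oxy]heptyl}oxolan-2-yl]-1,2-dioxane | CC(C)(C)[Si](C)(C)OCCCCCCC[C@@H]1CC[C@@H]([C@H]2CC[C@H](CCO[Si](c3ccccc3)(c3ccccc3)C(C)(C)C)OO2)O1
A8 | alternative 3 | methyl (2E,6E,10R,17Z,19E)-10-hydroxytetracosa-2,6,17,19,23-pentaenoate | C=CCC/C=C/C=C\CCCCCC[C@@H](O)CC/C=C/CC/C=C/C(=O)OC
A9 | alternative 3 | dirhenium heptoxide, Re2O7 | O=[Re](=O)(=O)O[Re](=O)(=O)=O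
A10 | alternative 3 | 2,6-dimethylpyridine | Cc1cccc(C)n1
A11 | alternative 3 | methyl (2E,6S)-6-hydroxy-6-{(2S,5R)-5-[(7Z,9E)-tetradeca-7,9,13-trien-1-yl]oxolan-2-yl}hex-2-enoate | C=CCC/C=C/C=C\CCCCCC[C@@H]1CC[C@@H]([C@@H](O)CC/C=C/C(=O)OC)O1
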